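**Retrosynthetic overview**
1. Structural feature: the benzo ring of the benzofuran (C3a, C4, C5, C6, C7, C7a) carries acetyl at C5 next to hydroxyl at C6, with C4 and C7 unsubstituted. This is the pattern that a 1,1-dioxygenated diene and but-3-yn-2-one deliver, so this ring is built last and de novo.
2. Key disconnection: benzofuran bonds C3a–C4 and C5–C6, by [4+2] cycloaddition of a furan-2-yl ketene silyl acetal (exocyclic C=C plus furan C2=C3) with butynone, then aromatisation by loss of methanol.
3. Precursor: the ketene acetal comes from a furan-2-ylacetate; its CH2CO2Me arm from furan C5–H borylation and coupling with methyl bromoacetate; the carbinol methyl from catalyst-controlled Me2Zn addition to an aryl ketone; the CH(CH3)–furan bond from Rh/(R)-BINAP addition of furan-2-ylboronic acid to the crotonoyl chromene.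
4. Ring order: pyran ring of the chromene first (phenol plus enal), the furan ring is bought, the benzo ring of the benzofuran is closed last.

Key step: step 10

Assumption: the ketene silyl acetal is drawn as its (Z) isomer; an (E)/(Z) mixture would converge on the same benzofuran, because the acetal carbon becomes the aromatic carbon C6.

**Step 1**
Reactants: 1 1-(4-hydroxy-2-methoxyphenyl)ethanone; 2 3-methylbut-2-enal
Product: 3 1-(7-methoxy-2,2-dimethyl-2H-chromen-6-yl)ethanone
Conditions: 2 (2 equiv), pyridine, 140 °C, sealed tube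
Reagents that add atoms: none
Why: Base-mediated phenol–enal chromenylation (C-alkylation ortho to the phenol, dehydration to an ortho-quinone methide, oxa-6π electrocyclisation) forms the pyran ring, and attack is expected at the ring carbon para to OMe, as with 3-methoxyphenol, because the other ortho carbon is flanked by OH and OMe.

**Step 2**
Reactants: 3 1-(7-methoxy-2,2-dimethyl-2H-chromen-6-yl)ethanone; 4 acetaldehyde
Product: 6 3-hydroxy-1-(7-methoxy-2,2-dimethyl-2H-chromen-6-yl)butan-1-one (racemic at C3), via lithium enolate 5 (not isolated)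
Conditions: LiN(iPr)2, THF, −78 °C; 4, −78 °C; AcOH quench at −78 °C
Reagents that add atoms: none
Why: Directed aldol addition of the preformed kinetic lithium enolate of the methyl ketone to acetaldehyde at −78 °C avoids acetaldehyde self-condensation, and the racemic carbinol centre is removed in step 3.

**Step 3**
Reactants: 6 3-hydroxy-1-(7-methoxy-2,2-dimethyl-2H-chromen-6-yl)butan-1-one
Product: 8 (2E)-1-(7-methoxy-2,2-dimethyl-2H-chromen-6-yl)but-2-en-1-one, via β-mesyloxy ketone 7 (not isolated)
Conditions: MsCl, Et3N (excess), CH2Cl2, 0 → 25 °C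
Reagents that add atoms: none
Why: Mesylation followed by E1cB elimination with Et3N (aldol dehydration) gives the conjugated enone, the (E) isomer being the thermodynamically favoured one.

**Step 4**
Reactants: 8 (2E)-1-(7-methoxy-2,2-dimethyl-2H-chromen-6-yl)but-2-en-1-one; 9 furan-2-ylboronic acid
Product: 10 (3S)-3-(furan-2-yl)-1-(7-methoxy-2,2-dimethyl-2H-chromen-6-yl)butan-1-one
Conditions: [Rh(nbd)2]BF4 (3 mol%), (R)-BINAP (3.3 mol%), Et3N, dioxane/H2O (10:1), 30 °C; 9 (3 equiv) added in portions
Reagents that add atoms: none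
Why: Hayashi–Miyaura rhodium-catalysed asymmetric 1,4-addition of a boronic acid to an (E)-enone, in which the (R)-BINAP complex delivers the furyl group to the enone face that gives the (S) centre (the sense known for aryl additions to (E)-crotonyl acceptors), while the mild base and low temperature limit protodeboronation, which the excess of 9 offsets.

**Step 5**
Reactants: 10 (3S)-3-(furan-2-yl)-1-(7-methoxy-2,2-dimethyl-2H-chromen-6-yl)butan-1-one
Product: 11 (2S,4S)-4-(furan-2-yl)-2-(7-methoxy-2,2-dimethyl-2H-chromen-6-yl)pentan-2-ol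
Conditions: Me2Zn (3 equiv), Ti(OiPr)4 (1.2 equiv), bis(hydroxycamphorsulfonamide) ligand of trans-cyclohexane-1,2-diamine (10 mol%), toluene/hexanes, 25 °C; H2O
Reagents that add atoms: dimethylzinc, C[Zn]C
Why: Titanium-promoted addition of a dialkylzinc to an aryl alkyl ketone catalysed by a chiral bis(sulfonamide) diol, with the ligand enantiomer chosen to deliver methyl to the Re face of the carbonyl (O > aryl > CH2), sets the (S) carbinol under catalyst control because the catalyst distinguishes the aryl group from the CH2 chain and the remote C4 centre exerts little bias.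

**Step 6**
Reactants: 11 (2S,4S)-4-(furan-2-yl)-2-(7-methoxy-2,2-dimethyl-2H-chromen-6-yl)pentan-2-ol
Product: 12 triethyl{[(2S,4S)-4-(furan-2-yl)-2-(7-methoxy-2,2-dimethyl-2H-chromen-6-yl)pentan-2-yl]oxy}silane
Conditions: TESOTf, 2,6-lutidine, CH2Cl2, −78 → 0 °C
Reagents that add atoms: triethylsilyl trifluoromethanesulfonate, CC[Si](CC)(CC)OS(=O)(=O)C(F)(F)F
Why: Silyl ether formation with a silyl triflate and a hindered pyridine base is fast enough at low temperature for a tertiary alcohol and avoids ionising the electron-rich benzylic carbinol, whose proton would otherwise quench the ketene acetal and the borylation reagents later.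

**Step 7**
Reactants: 12 triethyl{[(2S,4S)-4-(furan-2-yl)-2-(7-methoxy-2,2-dimethyl-2H-chromen-6-yl)pentan-2-yl]oxy}silane
Product: 13 triethyl{[(2S,4S)-2-(7-methoxy-2,2-dimethyl-2H-chromen-6-yl)-4-[5-(4,4,5,5-tetramethyl-1,3,2-dioxaborolan-2-yl)furan-2-yl]pentan-2-yl]oxy}silane
Conditions: [Ir(OMe)(cod)]2 (1.5 mol%), 4,4'-di-tert-butyl-2,2'-bipyridine (3 mol%), B2pin2 (0.6 equiv), THF, 25 °C
Reagents that add atoms: bis(pinacolato)diboron, CC1(C)OB(OC1(C)C)B1OC(C)(C)C(C)(C)O1
Why: Iridium-catalysed aromatic C–H borylation is sterically governed and fastest at the free α-position of a 2-alkylfuran, whereas both arene C–H bonds of the chromene are flanked by two substituents, and it spares the electron-rich chromene alkene and the C8–H between the two ring oxygens, which electrophilic halogenation or butyllithium metalation of the furan would endanger.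

**Step 8**
Reactants: 13 the furyl pinacol boronate of step 7; 14 methyl bromoacetate
Product: 15 methyl {5-[(2S,4S)-4-(7-methoxy-2,2-dimethyl-2H-chromen-6-yl)-4-(triethylsilyloxy)pentan-2-yl]furan-2-yl}acetate
Conditions: Pd(OAc)2 (3 mol%), P(1-naphthyl)3 (9 mol%), K3PO4, THF/H2O, 25 °C
Reagents that add atoms: none
Why: Palladium-catalysed Suzuki–Miyaura-type sp2–sp3 coupling of an arylboronate with an α-bromoacetate, proceeding by oxidative addition of the C–Br bond to a palladium enolate, transmetalation of the furyl group and reductive elimination, attaches the CH2CO2Me arm at room temperature under conditions that leave the TES ether and the chromene untouched.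

**Step 9**
Reactants: 15 methyl {5-[(2S,4S)-4-(7-methoxy-2,2-dimethyl-2H-chromen-6-yl)-4-(triethylsilyloxy)pentan-2-yl]furan-2-yl}acetate
Product: 17 tert-butyl{[(1Z)-1-methoxy-2-{5-[(2S,4S)-4-(7-methoxy-2,2-dimethyl-2H-chromen-6-yl)-4-(triethylsilyloxy)pentan-2-yl]furan-2-yl}ethenyl]oxy}dimethylsilane, via lithium ester enolate 16 (not isolated)
Conditions: LiN(iPr)2, THF/DMPU, −78 °C; TBSCl, −78 → 0 °C; pentane, filtration, no chromatography
Reagents that add atoms: tert-butyldimethylsilyl chloride, CC(C)(C)[Si](C)(C)Cl
Why: Ester enolisation with lithium diisopropylamide and O-silylation with TBSCl (ketene silyl acetal formation, as used for Ireland–Claisen substrates) should give the furyl ketene acetal mainly as the isomer with furan and silyloxy cis in the presence of DMPU, the ester α-CH2 being the only acidic site.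

**Step 10**
Reactants: 17 the (Z)-ketene silyl acetal of step 9; 18 but-3-yn-2-one
Product: 20 1-{6-(tert-butyldimethylsilyloxy)-2-[(2S,4S)-4-(7-methoxy-2,2-dimethyl-2H-chromen-6-yl)-4-(triethylsilyloxy)pentan-2-yl]-1-benzofuran-5-yl}ethanone, via 3a,6-dihydrobenzofuran cycloadduct 19 (not isolated)
Conditions: 18 (3 equiv), BHT (cat.), toluene, 80 → 110 °C, sealed tube, no Lewis acid
Reagents that add atoms: none
Why: Proposed new method: the ketene silyl acetal turns the exocyclic C=C and the furan C2=C3 bond into an electron-rich 1,1-dioxygenated diene that should add to the ynone in a concerted, asynchronous normal-demand [4+2] cycloaddition, after which cycloadduct 19 loses methanol by 1,4-elimination of the doubly allylic C3a–H and the C6 methoxy group to give the aromatic silyl ether. The closest known reaction types are Brassard-type benzannulations of vinylketene acetals with ynones and extra-annular Diels–Alder reactions of 2-vinylfurans with alkynes that aromatise to benzofurans, but a furan double bond serving as the second half of a ketene acetal diene has not been shown. The benzo ring closes intermolecularly by this cycloaddition, which forms C3a–C4 and C5–C6 in one operation. No lasting stereocentre is made, since C3a and C6 of 19 become sp2 on aromatisation and the two existing centres are remote from the reacting π system. Regioselectivity is needed and rests on matched polarisation: the acetal oxygens and the furan oxygen both enlarge the HOMO coefficient at furan C3, which bonds to the unsubstituted alkyne carbon, so the acetal carbon bonds to the acyl-bearing carbon and acetyl ends up at C5 next to the oxygen at C6. Periselectivity over Mukaiyama–Michael addition at the acetal α-carbon, [2+2] addition and addition across the furan 2,5-positions is the open point, and heating without Lewis acid is chosen to favour the concerted pathway.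

**Step 11**
Reactants: 20 the bis-silyl ether of step 10
Product: 21 1-{6-hydroxy-2-[(2S,4S)-4-hydroxy-4-(7-methoxy-2,2-dimethyl-2H-chromen-6-yl)pentan-2-yl]-1-benzofuran-5-yl}ethanone (CNP0233723.1)
Conditions: TBAF (2.5 equiv), THF, 0 → 25 °C
Reagents that add atoms: none
Why: Fluoride-induced desilylation removes the aryl TBS ether and the tertiary TES ether in one operation under non-acidic conditions, which the dehydration-prone tertiary benzylic alcohol requires.

**Compound list**
1 | 1-(4-hydroxy-2-methoxyphenyl)ethanone | CC(=O)c1ccc(O)cc1OC | starting material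
2 | 3-methylbut-2-enal | CC(C)=CC=O | starting material
3 | 1-(7-methoxy-2,2-dimethyl-2H-chromen-6-yl)ethanone | COc1cc2c(cc1C(C)=O)C=CC(C)(C)O2 | intermediate
4 | acetaldehyde | CC=O | starting material
5 | lithium enolate of 3 | COc1cc2c(cc1C(=C)O[Li])C=CC(C)(C)O2 | intermediate (not isolated)
6 | 3-hydroxy-1-(7-methoxy-2,2-dimethyl-2H-chromen-6-yl)butan-1-one (racemic) | COc1cc2c(cc1C(=O)CC(C)O)C=CC(C)(C)O2 | intermediate
7 | 4-(7-methoxy-2,2-dimethyl-2H-chromen-6-yl)-4-oxobutan-2-yl methanesulfonate (racemic) | COc1cc2c(cc1C(=O)CC(C)OS(C)(=O)=O)C=CC(C)(C)O2 | intermediate (not isolated)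
8 | (2E)-1-(7-methoxy-2,2-dimethyl-2H-chromen-6-yl)but-2-en-1-one | COc1cc2c(cc1C(=O)/C=C/C)C=CC(C)(C)O2 | intermediate
9 | furan-2-ylboronic acid | OB(O)c1ccco1 | starting material
10 | (3S)-3-(furan-2-yl)-1-(7-methoxy-2,2-dimethyl-2H-chromen-6-yl)butan-1-one | COc1cc2c(cc1C(=O)C[C@H](C)c1ccco1)C=CC(C)(C)O2 | intermediate
11 | (2S,4S)-4-(furan-2-yl)-2-(7-methoxy-2,2-dimethyl-2H-chromen-6-yl)pentan-2-ol | COc1cc2c(cc1[C@@](C)(O)C[C@H](C)c1ccco1)C=CC(C)(C)O2 | intermediate
12 | triethyl{[(2S,4S)-4-(furan-2-yl)-2-(7-methoxy-2,2-dimethyl-2H-chromen-6-yl)pentan-2-yl]oxy}silane | COc1cc2c(cc1[C@@](C)(O[Si](CC)(CC)CC)C[C@H](C)c1ccco1)C=CC(C)(C)O2 | intermediate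
13 | triethyl{[(2S,4S)-2-(7-methoxy-2,2-dimethyl-2H-chromen-6-yl)-4-[5-(4,4,5,5-tetramethyl-1,3,2-dioxaborolan-2-yl)furan-2-yl]pentan-2-yl]oxy}silane | COc1cc2c(cc1[C@@](C)(O[Si](CC)(CC)CC)C[C@H](C)c1ccc(B3OC(C)(C)C(C)(C)O3)o1)C=CC(C)(C)O2 | intermediate
14 | methyl bromoacetate | COC(=O)CBr | starting material
15 | methyl {5-[(2S,4S)-4-(7-methoxy-2,2-dimethyl-2H-chromen-6-yl)-4-(triethylsilyloxy)pentan-2-yl]furan-2-yl}acetate | COc1cc2c(cc1[C@@](C)(O[Si](CC)(CC)CC)C[C@H](C)c1ccc(CC(=O)OC)o1)C=CC(C)(C)O2 | intermediate
16 | lithium enolate of 15 | COc1cc2c(cc1[C@@](C)(O[Si](CC)(CC)CC)C[C@H](C)c1ccc(/C=C(/OC)O[Li])o1)C=CC(C)(C)O2 | intermediate (not isolated)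
17 | tert-butyl{[(1Z)-1-methoxy-2-{5-[(2S,4S)-4-(7-methoxy-2,2-dimethyl-2H-chromen-6-yl)-4-(triethylsilyloxy)pentan-2-yl]furan-2-yl}ethenyl]oxy}dimethylsilane | COc1cc2c(cc1[C@@](C)(O[Si](CC)(CC)CC)C[C@H](C)c1ccc(/C=C(/OC)O[Si](C)(C)C(C)(C)C)o1)C=CC(C)(C)O2 | intermediate
18 | but-3-yn-2-one | CC(=O)C#C | starting material
19 | 1-{6-(tert-butyldimethylsilyloxy)-6-methoxy-2-[(2S,4S)-4-(7-methoxy-2,2-dimethyl-2H-chromen-6-yl)-4-(triethylsilyloxy)pentan-2-yl]-3a,6-dihydro-1-benzofuran-5-yl}ethanone (mixture of isomers at C3a and C6) | COc1cc2c(cc1[C@@](C)(O[Si](CC)(CC)CC)C[C@H](C)C1=CC3C=C(C(C)=O)C(OC)(O[Si](C)(C)C(C)(C)C)C=C3O1)C=CC(C)(C)O2 | intermediate (not isolated)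
20 | 1-{6-(tert-butyldimethylsilyloxy)-2-[(2S,4S)-4-(7-methoxy-2,2-dimethyl-2H-chromen-6-yl)-4-(triethylsilyloxy)pentan-2-yl]-1-benzofuran-5-yl}ethanone | COc1cc2c(cc1[C@@](C)(O[Si](CC)(CC)CC)C[C@H](C)c1cc3cc(C(C)=O)c(O[Si](C)(C)C(C)(C)C)cc3o1)C=CC(C)(C)O2 | intermediate
21 | 1-{6-hydroxy-2-[(2S,4S)-4-hydroxy-4-(7-methoxy-2,2-dimethyl-2H-chromen-6-yl)pentan-2-yl]-1-benzofuran-5-yl}ethanone | COc1cc2c(cc1[C@@](C)(O)C[C@H](C)c1cc3cc(C(C)=O)c(O)cc3o1)C=CC(C)(C)O2 | target

**Step count and risks**
Total step count: 11. Longest linear sequence: 11 steps (1 → 21).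

Steps most likely to fail:

Step 10 (key cycloaddition). The acetal α-carbon may add to the ynone in a Mukaiyama–Michael sense without ring closure. The ketene acetal C=C may undergo [2+2] addition, or be protodesilylated by traces of acid. On aromatisation silanol may be expelled in place of methanol, which would leave an aryl methyl ether. The fallback builds the benzofuran from an alkyne and an ortho-iodophenol by known chemistry. It sets out from enone 8. Rhodium-catalysed asymmetric conjugate alkynylation with (triisopropylsilyl)acetylene ([Rh(OAc)(C2H4)2]2, DTBM-SEGPHOS enantiomer chosen for the (S) centre, dioxane, 80 °C) should give β-alkynyl ketone F1. Catalyst-controlled methyl addition as in step 5 should give tertiary alcohol F2, and TBAF should free terminal alkyne F3. Sonogashira coupling of F3 with 1-(2,4-dihydroxy-5-iodophenyl)ethanone F4 (made by iodination of 1-(2,4-dihydroxyphenyl)ethanone) under PdCl2(PPh3)2, CuI and Et3N in DMF at 60 °C is followed in the same flask by 5-endo-dig attack of the hydroxyl para to the acetyl group on the alkyne. This closes the furan ring and comes back to the route at target 21.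

Step 4 (furyl transfer). Protodeboronation of the furylboronic acid may outrun transmetalation so that conversion stalls, and a heteroaryl group may be transferred with lower enantioselectivity than an aryl group. The fallback creates the centre by hydride delivery and not by furyl transfer. It sets out from 8. Mizoroki–Heck arylation with 2-bromofuran (Pd(OAc)2, P(o-tolyl)3, Et3N, DMF, 90 °C) should give β,β-disubstituted (E)-enone F5. Asymmetric conjugate reduction with CuH generated from Cu(OAc)2, DTBM-SEGPHOS and polymethylhydrosiloxane (tBuOH, toluene) should then give 10, where the route resumes.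

Step 5 (methyl addition). Addition to the ortho-methoxy aryl ketone may be slow and facial control incomplete, which would give a mixture of C2 epimers. The fallback is a stereospecific lithiation–borylation that sets out from 10. CBS reduction ((R)-2-methyl-CBS-oxazaborolidine, BH3·SMe2) should give secondary alcohol F6, and carbamoylation (iPr2NCOCl, Et3N) should give carbamate F7. Deprotonation with sBuLi in Et2O at −78 °C, addition of 2,4,4,5,5-pentamethyl-1,3,2-dioxaborolane and warming should induce 1,2-migration of methyl with inversion at carbon to tertiary boronate F8. Oxidation with NaOH/H2O2 proceeds with retention, so that overall H is replaced by CH3 with retention, and the sequence comes back to the route at 11.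

**Further compounds**
F1 | step 10 | (3S)-1-(7-methoxy-2,2-dimethyl-2H-chromen-6-yl)-3-methyl-5-[tri(propan-2-yl)silyl]pent-4-yn-1-one | COc1cc2c(cc1C(=O)C[C@H](C)C#C[Si](C(C)C)(C(C)C)C(C)C)C=CC(C)(C)O2
F2 | step 10 | (2S,4S)-2-(7-methoxy-2,2-dimethyl-2H-chromen-6-yl)-4-methyl-6-[tri(propan-2-yl)silyl]hex-5-yn-2-ol | COc1cc2c(cc1[C@@](C)(O)C[C@H](C)C#C[Si](C(C)C)(C(C)C)C(C)C)C=CC(C)(C)O2
F3 | step 10 | (2S,4S)-2-(7-methoxy-2,2-dimethyl-2H-chromen-6-yl)-4-methylhex-5-yn-2-ol | COc1cc2c(cc1[C@@](C)(O)C[C@H](C)C#C)C=CC(C)(C)O2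
F4 | step 10 | 1-(2,4-dihydroxy-5-iodophenyl)ethanone | CC(=O)c1cc(I)c(O)cc1O
F5 | step 4 | (2E)-3-(furan-2-yl)-1-(7-methoxy-2,2-dimethyl-2H-chromen-6-yl)but-2-en-1-one | COc1cc2c(cc1C(=O)/C=C(\C)c1ccco1)C=CC(C)(C)O2
F6 | step 5 | (1S,3S)-3-(furan-2-yl)-1-(7-methoxy-2,2-dimethyl-2H-chromen-6-yl)butan-1-ol | COc1cc2c(cc1[C@@H](O)C[C@H](C)c1ccco1)C=CC(C)(C)O2
F7 | step 5 | (1S,3S)-3-(furan-2-yl)-1-(7-methoxy-2,2-dimethyl-2H-chromen-6-yl)butyl N,N-di(propan-2-yl)carbamate | COc1cc2c(cc1[C@@H](OC(=O)N(C(C)C)C(C)C)C[C@H](C)c1ccco1)C=CC(C)(C)O2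
F8 | step 5 | 2-[(2R,4S)-4-(furan-2-yl)-2-(7-methoxy-2,2-dimethyl-2H-chromen-6-yl)pentan-2-yl]-4,4,5,5-tetramethyl-1,3,2-dioxaborolane | COc1cc2c(cc1[C@@](C)(B3OC(C)(C)C(C)(C)O3)C[C@H](C)c1ccco1)C=CC(C)(C)O2
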